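The runs were computed on assumed constants; noise was put on by code.

Follow the rate, not the concentrations, through these flasks.

| setting | Monday's | Sunday's | Tuesday's | gamma | theta | eta |
|---|---|---|---|---|---|---|
| electrophile | 0.20 M | 0.20 M | 0.20 M | 0.20 M | 0.20 M | 0.20 M |
| nucleophile | 0.18 M | 0.45 M | 1 M | 0.220 M | 0.440 M | 0.880 M |
| remark | run made earlier | run made earlier | run made earlier |  |  |  |
| time |  |  |  | 4.0 min | 4.0 min | 4.0 min |

| run | time / s | electrophile / % | target / % |
|---|---|---|---|
| Monday's | 10.0 | 97.1 | 2.2 |
| Monday's | 30.0 | 90.9 | 6.3 |
| Monday's | 60.0 | 86.9 | 10.4 |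
| Monday's | 80.0 | 82.9 | 12.5 |
| Monday's | 120 | 79.9 | 15.7 |
| Sunday's | 25.0 | 86.5 | 12.9 |
| Sunday's | 50.0 | 75.1 | 22.1 |
| Sunday's | 80.0 | 63.7 | 29.6 |
| Sunday's | 90.0 | 62.5 | 31.1 |
| Sunday's | 120 | 52.5 | 33.6 |
| Tuesday's | 10.0 | 87.8 | 13.5 |
| Tuesday's | 20.0 | 77.2 | 24.1 |
| Tuesday's | 30.0 | 67.0 | 30.9 |
| Tuesday's | 60.0 | 44.8 | 46.6 |
| Tuesday's | 120 | 23.7 | 52.9 |

(standard deviation of a reading: 1 percentage point)

- what is said of acid set free includes crystals
- crystals is a solid; its amount is given per volume of the solution
- on the list of suspects stand: target -> over-reaction product; electrophile + nucleophile -> acid set free + target; nucleophile + acid set free <-> protonated nucleophile; crystals <-> acid set free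

* part of the electrophile that has reacted at the end, gamma
* part of the electrophile that has reacted at the end, theta
* part of the electrophile that has reacted at the end, eta
* what raising the concentration of nucleophile from its lowest to its highest value here does to the part of the electrophile that has reacted (changes below 5 percentage points count as none) (no change / it rises / it falls)

Tuesday's run gives the speed. After 30.0 s its electrophile stands at 67.0%, and allowing for the nucleophile spent meanwhile, this reads as a specific rate of 0.858 min⁻¹ at 1 M of nucleophile. The start is pseudo-first-order, so I scale this with the nucleophile charge: 0.189 min⁻¹ in gamma, 0.377 min⁻¹ in theta, 0.755 min⁻¹ in eta.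

Two factors slow it. One is the part of the electrophile left. The other is the part of the nucleophile left, which falls with the spending ratio. The spending ratio of gamma, 1.82, is the nucleophile its whole electrophile charge would take at two per electrophile, over the nucleophile charged; theta has 0.909, eta 0.455. Two is the count if acid set free binds a second nucleophile as protonated nucleophile.

Monday's run tests this. At 120 s, one nucleophile per electrophile reckons to 23.3% reacted and two to 20.5%; the readings show 20.1%, with a scatter of 1 percentage point.

Summing the slowing over 4.0 min, I reckon 36.0% reacted in gamma, 61.8% in theta and 88.5% in eta. At that point gamma's nucleophile factor, 34.5%, is lower than its electrophile factor, 64.0%. In eta the order reverses, 59.8% against 11.5%.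

The forecast stands a little higher, at 37%, 63% and 89%, with the trend: it rises. Of the acid it says: “Perhaps acid crystallising spares some nucleophile, though this is uncertain.”

The flasks give 39.9%, 65.1% and 89.6%, a change of 50 points from gamma to eta: it rises.

    target → over-reaction product (k = 0.00462 s⁻¹)
    electrophile + nucleophile → acid set free + target (k = 0.0149 L mol⁻¹ s⁻¹)
    nucleophile + acid set free ⇌ protonated nucleophile, settled at all times (K = 93.8 L mol⁻¹)
    crystals ⇌ acid set free, rate k4*(cs4 - [acid set free]) while solid is left; crystals form when [acid set free] > cs4 (solubility = 2.70 mM, k = 0.925 s⁻¹)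

The percentage does not show what stands in gamma at 4.00 min: crystals at 0.0463 M, and free nucleophile at 50% of its charge, more than the 27.4% that a spending ratio of 1.82 gives at that conversion. One more flask like eta, charged with 0.35 M of nucleophile, has a spending ratio of 1.14; the reckoning gives 52.5% there, and that flask has reacted 56.2%.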